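## Retrosynthetic overview

- The aldehyde comes from an isopropenyl group by allylic oxidation; the acetate and the cis-lactone come together from a 4-keto lactol by an internal hydride shift; the angelate comes from a ring ketone by reduction and acylation.
- The oxolane ring (second ring, later the lactone) is closed by intramolecular SN2 attack of a side-chain acetal oxygen on an α-bromo ketone, which fixes the C–O bond cis to the side chain.
- The quaternary carbon and its neighbour come from conjugate addition of isopropenyl to a 2-methyl enone with aldol trapping by acetaldehyde, then dehydration to the vinyl group.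
- The first stereocentre comes from an enantioselective Rh(acac)(C2H4)2/(R)-BINAP 1,4-addition of an acrolein-acetal α-anion equivalent to the unsubstituted enone arm of a quinone monoketal.
- Key step and first ring: the carbocycle is taken intact from o-cresol by oxidative dearomatization to 4,4-dimethoxy-2-methylcyclohexa-2,5-dien-1-one; all six ring stereocentres are then set on this flat dienone.

Assumption: the target is taken exactly as the SMILES defines it, i.e. (3aR,4S,5R,6S,7S,7aR) with a cis-fused lactone and a (Z)-2-methylbut-2-enoate (angelate) ester.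

Convention for names: α is the face of the ethenyl group on the quaternary ring carbon, β is the face of its methyl group. Acetal, lactol and carbinol carbons that are formed as epimer mixtures and destroyed later are left open in the SMILES.

## Route

Step 1
Reactants: 1 2-methylphenol (o-cresol)
Product: 3 4,4-dimethoxy-2-methylcyclohexa-2,5-dien-1-one, via 4-methoxy-2-methylphenol 2 (not isolated)
Conditions: PhI(OAc)2 (2.2 equiv), MeOH, 0 °C to rt
Reagents that add atoms: methanol (CO)
Why: Oxidative dearomatization of a phenol with a trivalent iodine reagent, run as two successive two-electron oxidations: methanol attacks the free para position, the resulting 4-methoxyphenol is oxidised again and trapped at the same carbon, giving an achiral p-quinone monoketal whose two enone arms differ only by the methyl group.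

Step 2
Reactants: 3 4,4-dimethoxy-2-methylcyclohexa-2,5-dien-1-one; 4 2-bromo-3,3-diethoxyprop-1-ene
Product: 7 (5R)-5-(3,3-diethoxyprop-1-en-2-yl)-4,4-dimethoxy-2-methylcyclohex-2-en-1-one, via alkenyllithium 5 (not isolated), via lithium alkenyltrimethoxyborate 6 (not isolated)
Conditions: 4, t-BuLi (2 equiv), Et2O, −78 °C; B(OMe)3; then 3, Rh(acac)(C2H4)2 (3 mol %), (R)-BINAP (3.3 mol %), dioxane/H2O (10:1), 60 °C
Reagents that add atoms: none
Why: Hayashi–Miyaura asymmetric 1,4-addition of an in situ alkenylborate: the alkenyl–rhodium species (monovalent rhodium) inserts only the unsubstituted enone arm because the 2-methyl arm is too hindered, and (R)-BINAP, chosen by analogy with the known facial sense for 2-cyclohexenone, sets the (5R) centre that becomes the lactone ring-fusion carbon.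

Step 3
Reactants: 7 (5R)-5-(3,3-diethoxyprop-1-en-2-yl)-4,4-dimethoxy-2-methylcyclohex-2-en-1-one; 8 prop-1-en-2-ylmagnesium bromide; 9 acetaldehyde
Product: 11 5-(3,3-diethoxyprop-1-en-2-yl)-2-(1-hydroxyethyl)-4,4-dimethoxy-2-methyl-3-(prop-1-en-2-yl)cyclohexan-1-one (3-isopropenyl trans to the C5 side chain and cis to the 2-methyl; carbinol epimers), via magnesium enolate 10 (not isolated)
Conditions: 8 (1.5 equiv), CuBr·SMe2 (10 mol %), THF, −40 °C; then 9, −78 °C; aq. NH4Cl
Reagents that add atoms: none
Why: Copper-catalysed conjugate addition with aldol trapping (three-component coupling): the organocopper adds axially to C3 anti to the C5 side chain (3,5-trans), and the tetrasubstituted enolate is attacked by acetaldehyde on the face opposite the new isopropenyl group, which sets the quaternary carbon with methyl cis and the two-carbon unit trans to the isopropenyl group.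

Step 4
Reactants: 11 aldol adduct
Product: 12 (2S,3S,5R)-5-(3,3-diethoxyprop-1-en-2-yl)-2-ethenyl-4,4-dimethoxy-2-methyl-3-(prop-1-en-2-yl)cyclohexan-1-one
Conditions: Ph2S[OC(CF3)2Ph]2 (Martin sulfurane), CH2Cl2, 0 °C to rt
Reagents that add atoms: none
Why: Martin sulfurane dehydration: the alkoxysulfonium intermediate can only lose a proton from the methyl group because the other neighbour is quaternary, so the terminal vinyl group forms without base (no retro-aldol) and no stereocentre is touched.

Step 5
Reactants: 12 vinyl ketone
Product: 15 cis-fused 2-ethoxy-6-ethenyl-4,4-dimethoxy-6-methyl-3-methylidene-5-(prop-1-en-2-yl)octahydro-1-benzofuran-7-one (O1 and C3 α; 5-isopropenyl β; C2 epimers), via lithium enolate 13 (not isolated), via bromo ketone 14 (not isolated)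
Conditions: LiN(SiMe3)2, THF, −78 °C; BrCl2C–CCl2Br; then 60 °C
Reagents that add atoms: none
Why: Proposed new method: enolate bromination at C6 (the only enolisable position) is followed by intramolecular SN2 displacement of the α-keto bromide by an acetal oxygen of the adjacent side chain and loss of bromoethane from the oxonium ion, the closest known reactions being the thermal cyclisation of 4-halobutanal acetals to 2-alkoxytetrahydrofurans and SN2 lactonisation onto α-bromo ketones; backside attack from the side-chain face makes the new C–O bond cis to the side chain whichever bromide epimer forms first, because lithium bromide interconverts the epimers.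

Step 6
Reactants: 15 bicyclic ketone
Product: 16 the corresponding 7α-alcohol, 2-ethoxy-6-ethenyl-4,4-dimethoxy-6-methyl-3-methylidene-5-(prop-1-en-2-yl)octahydro-1-benzofuran-7-ol (7-OH cis to O1)
Conditions: NaBH4, MeOH, −20 to 0 °C
Reagents that add atoms: none
Why: Substrate-controlled borohydride reduction: hydride attacks the C7 ketone from the convex β face, anti to the C7a–O bond (Felkin–Anh polar effect) and away from the cis-fused oxolane ring and the α-ethenyl group, giving the alcohol cis to the ring oxygen.

Step 7
Reactants: 16 7α-alcohol; 17 angelic acid ((Z)-2-methylbut-2-enoic acid)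
Product: 18 the 7α-angelate of 16
Conditions: 17, 2,4,6-trichlorobenzoyl chloride, Et3N, toluene, rt; then 16, 80 °C
Reagents that add atoms: none
Why: Yamaguchi-type esterification through the mixed anhydride of angelic acid, run hot in toluene without a nucleophilic catalyst, which acylates hindered secondary alcohols with retention of the (Z)-alkene geometry and touches no stereocentre.

Step 8
Reactants: 18 angelate ketal acetal
Product: 19 6-ethenyl-2-hydroxy-6-methyl-3-methylidene-4-oxo-5-(prop-1-en-2-yl)octahydro-1-benzofuran-7-yl (Z)-2-methylbut-2-enoate (lactol anomers)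
Conditions: PPTS, THF/H2O (4:1), 45 °C
Reagents that add atoms: water (O)
Why: Mild acid-catalysed acetal hydrolysis: the dimethyl ketal gives the C4 ketone and the cyclic ethyl acetal gives the lactol, while the low acidity avoids enolisation of the new ketone toward C3a or C5 (no epimerisation, alkene migration or furan formation) and leaves the angelate intact.

Step 9
Reactants: 19 keto lactol
Product: 21 4β-acetoxy-6-ethenyl-6-methyl-3-methylidene-2-oxo-5β-(prop-1-en-2-yl)octahydro-1-benzofuran-7α-yl (Z)-2-methylbut-2-enoate, via hydroxy lactone 20 (not isolated)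
Conditions: SmI2 (20 mol %), PhCHO (20 mol %), THF, −10 °C to rt; then Ac2O, pyridine, DMAP, rt
Reagents that add atoms: acetic anhydride (CC(=O)OC(C)=O)
Why: Proposed new method: an intramolecular Evans–Tishchenko redox step in which the lactol, bound as a trivalent samarium alkoxide, transfers its anomeric hydride to the neighbouring C4 ketone through a cyclic Meerwein–Ponndorf–Verley-type transition state, so the lactol becomes the lactone and the hydride necessarily arrives on the α face to give the 4β-alcohol anti to O1 (closest known reactions: the intermolecular Evans–Tishchenko anti-1,3-diol synthesis and the Tishchenko lactonisation of keto aldehydes); the alkoxide is then acetylated in the same flask.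

Step 10
Reactants: 21 acetoxy lactone
Product: 22 (3aR,4S,5R,6S,7S,7aR)-4-(acetyloxy)-6-ethenyl-6-methyl-3-methylidene-2-oxo-5-(3-oxoprop-1-en-2-yl)octahydro-1-benzofuran-7-yl (2Z)-2-methylbut-2-enoate
Conditions: SeO2 (2 equiv), 1,4-dioxane, 80 °C
Reagents that add atoms: selenium dioxide (O=[Se]=O)
Why: Riley allylic oxidation (ene reaction, [2,3]-sigmatropic shift, then oxidation to the aldehyde): the isopropenyl group is the only electron-rich alkene with allylic hydrogens (the vinyl group has none and the other two alkenes are deactivated by carbonyl groups), and its methyl group reacts in preference to the ring methine, giving the 2-substituted propenal without changing any stereocentre.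

## Compound list

1 | 2-methylphenol (o-cresol) | Cc1ccccc1O | starting material
2 | 4-methoxy-2-methylphenol | COc1ccc(O)c(C)c1 | intermediate
3 | 4,4-dimethoxy-2-methylcyclohexa-2,5-dien-1-one | CC1=CC(OC)(OC)C=CC1=O | intermediate
4 | 2-bromo-3,3-diethoxyprop-1-ene | C=C(Br)C(OCC)OCC | starting material
5 | (3,3-diethoxyprop-1-en-2-yl)lithium | [Li]C(=C)C(OCC)OCC | intermediate
6 | lithium (3,3-diethoxyprop-1-en-2-yl)trimethoxyborate | [Li+].CO[B-](OC)(OC)C(=C)C(OCC)OCC | intermediate
7 | (5R)-5-(3,3-diethoxyprop-1-en-2-yl)-4,4-dimethoxy-2-methylcyclohex-2-en-1-one | O=C1C[C@H](C(=C)C(OCC)OCC)C(OC)(OC)C=C1C | intermediate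
8 | prop-1-en-2-ylmagnesium bromide | CC(=C)[Mg]Br | starting material
9 | acetaldehyde | CC=O | starting material
10 | bromomagnesium 5-(3,3-diethoxyprop-1-en-2-yl)-4,4-dimethoxy-2-methyl-3-(prop-1-en-2-yl)cyclohex-1-en-1-olate (3,5-trans) | CC1=C(O[Mg]Br)C[C@H](C(=C)C(OCC)OCC)C(OC)(OC)[C@H]1C(C)=C | intermediate
11 | 5-(3,3-diethoxyprop-1-en-2-yl)-2-(1-hydroxyethyl)-4,4-dimethoxy-2-methyl-3-(prop-1-en-2-yl)cyclohexan-1-one (2-hydroxyethyl and C5 chain α, 2-methyl and 3-isopropenyl β; carbinol epimers) | CC(O)[C@]1(C)C(=O)C[C@H](C(=C)C(OCC)OCC)C(OC)(OC)[C@H]1C(C)=C | intermediate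
12 | (2S,3S,5R)-5-(3,3-diethoxyprop-1-en-2-yl)-2-ethenyl-4,4-dimethoxy-2-methyl-3-(prop-1-en-2-yl)cyclohexan-1-one | C=C[C@]1(C)C(=O)C[C@H](C(=C)C(OCC)OCC)C(OC)(OC)[C@H]1C(C)=C | intermediate
13 | lithium enolate of 12 (C1–C6 enolate) | C=C[C@]1(C)C(O[Li])=C[C@H](C(=C)C(OCC)OCC)C(OC)(OC)[C@H]1C(C)=C | intermediate
14 | 6-bromo derivative of 12 (6β-bromine, trans to the 5α side chain) | C=C[C@]1(C)C(=O)[C@@H](Br)[C@H](C(=C)C(OCC)OCC)C(OC)(OC)[C@H]1C(C)=C | intermediate
15 | cis-fused 2-ethoxy-6-ethenyl-4,4-dimethoxy-6-methyl-3-methylidene-5-(prop-1-en-2-yl)octahydro-1-benzofuran-7-one (O1, C3 and ethenyl α; isopropenyl and methyl β; C2 epimers) | C=C[C@]1(C)C(=O)[C@@H]2OC(OCC)C(=C)[C@@H]2C(OC)(OC)[C@H]1C(C)=C | intermediate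
16 | 7α-alcohol of 15 (7-OH cis to O1) | C=C[C@]1(C)[C@H](O)[C@@H]2OC(OCC)C(=C)[C@@H]2C(OC)(OC)[C@H]1C(C)=C | intermediate
17 | angelic acid ((Z)-2-methylbut-2-enoic acid) | C/C=C(/C)C(=O)O | starting material
18 | 7α-angelate of 16 | C=C[C@]1(C)[C@H](OC(=O)/C(C)=C\C)[C@@H]2OC(OCC)C(=C)[C@@H]2C(OC)(OC)[C@H]1C(C)=C | intermediate
19 | 6-ethenyl-2-hydroxy-6-methyl-3-methylidene-4-oxo-5β-(prop-1-en-2-yl)octahydro-1-benzofuran-7α-yl (Z)-2-methylbut-2-enoate (lactol anomers) | C=C[C@]1(C)[C@H](OC(=O)/C(C)=C\C)[C@@H]2OC(O)C(=C)[C@@H]2C(=O)[C@H]1C(C)=C | intermediate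
20 | 6-ethenyl-4β-hydroxy-6-methyl-3-methylidene-2-oxo-5β-(prop-1-en-2-yl)octahydro-1-benzofuran-7α-yl (Z)-2-methylbut-2-enoate | C=C[C@]1(C)[C@H](OC(=O)/C(C)=C\C)[C@@H]2OC(=O)C(=C)[C@@H]2[C@@H](O)[C@H]1C(C)=C | intermediate
21 | 4β-acetoxy analogue of 20 | C=C[C@]1(C)[C@H](OC(=O)/C(C)=C\C)[C@@H]2OC(=O)C(=C)[C@@H]2[C@@H](OC(C)=O)[C@H]1C(C)=C | intermediate
22 | (3aR,4S,5R,6S,7S,7aR)-4-(acetyloxy)-6-ethenyl-6-methyl-3-methylidene-2-oxo-5-(3-oxoprop-1-en-2-yl)octahydro-1-benzofuran-7-yl (2Z)-2-methylbut-2-enoate | C=C[C@]1(C)[C@H](OC(=O)/C(C)=C\C)[C@@H]2OC(=O)C(=C)[C@@H]2[C@@H](OC(C)=O)[C@H]1C(=C)C=O | target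

## Step count and risks

Total step count: 10. Longest linear sequence: 10 steps (1 to 22); 4, 8, 9 and 17 are bought and enter directly.

The three steps most likely to fail:

Step 3 builds a very congested quaternary carbon in one flask, and the addition, the aldol or the later dehydration may be sluggish. The fallback sets out from 7: the same copper-catalysed addition of 8 is run with Me3SiCl to isolate the trimethylsilyl enol ether F1. MeLi then regenerates the lithium enolate, which adds to (phenylselanyl)acetaldehyde to give the β-hydroxy selenide F2. MsCl/Et3N removes the selanyl and hydroxyl groups by anti elimination and gives the vinyl ketone directly, so the route is rejoined at 12 and no carbinol dehydration is needed.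

Step 5 relies on a weakly nucleophilic acetal oxygen, and elimination or slow cyclisation could compete. The fallback sets out from 12: it is brominated as before but quenched cold so that 14 is isolated. Caesium formate with 18-crown-6 in MeCN displaces the bromide by SN2 with inversion to give the formate F3. KHCO3 in MeOH at 0 °C frees the ketol F4, and PPTS in CH2Cl2 over 4 Å molecular sieves closes the ethyl acetal, coming back to the route at 15.

Step 9 depends on an internal hydride transfer that has no direct precedent in this ring system, and the keto lactol can also eliminate or isomerise. The fallback sets out from 19: TEMPO/PhI(OAc)2 oxidises the lactol to the keto lactone F5. The ketone is then reduced under reagent control (Corey–Bakshi–Shibata oxazaborolidine with catecholborane at −78 °C, catalyst enantiomer chosen for α-face hydride delivery), which gives 20; this is acetylated as in step 9 and the route is rejoined at 21.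

Further compounds
F1 | step 3 | trimethylsilyl enol ether of the conjugate adduct, [5-(3,3-diethoxyprop-1-en-2-yl)-4,4-dimethoxy-2-methyl-3-(prop-1-en-2-yl)cyclohex-1-en-1-yl]oxy(trimethyl)silane (3,5-trans) | CC1=C(O[Si](C)(C)C)C[C@H](C(=C)C(OCC)OCC)C(OC)(OC)[C@H]1C(C)=C
F2 | step 3 | 5-(3,3-diethoxyprop-1-en-2-yl)-2-[1-hydroxy-2-(phenylselanyl)ethyl]-4,4-dimethoxy-2-methyl-3-(prop-1-en-2-yl)cyclohexan-1-one (ring configuration as in 11; carbinol epimers) | OC(C[Se]c1ccccc1)[C@]1(C)C(=O)C[C@H](C(=C)C(OCC)OCC)C(OC)(OC)[C@H]1C(C)=C
F3 | step 5 | 6α-formyloxy derivative of 12 (formate cis to the 5α side chain) | C=C[C@]1(C)C(=O)[C@H](OC=O)[C@H](C(=C)C(OCC)OCC)C(OC)(OC)[C@H]1C(C)=C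
F4 | step 5 | 6α-hydroxy derivative of 12 | C=C[C@]1(C)C(=O)[C@H](O)[C@H](C(=C)C(OCC)OCC)C(OC)(OC)[C@H]1C(C)=C
F5 | step 9 | 6-ethenyl-6-methyl-3-methylidene-2,4-dioxo-5β-(prop-1-en-2-yl)octahydro-1-benzofuran-7α-yl (Z)-2-methylbut-2-enoate | C=C[C@]1(C)[C@H](OC(=O)/C(C)=C\C)[C@@H]2OC(=O)C(=C)[C@@H]2C(=O)[C@H]1C(C)=C
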